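**Strategy**

Everything rests on the C5–C6 bond of ring A, the ten-membered carbocycle C1–C10. C6 is the γ-carbon of ring B, the butenolide O–C6–C7=C11–C12(=O), so ring B can be carried as an aromatic 2-silyloxyfuran whose only unsubstituted carbon is C6, while C4 next to C5 already holds its tertiary ether oxygen. In one operation the magnesium-chelated C5 aldehyde is attacked by C6: ring A closes, the furan turns into the C7=C11 butenolide, and the C5 and C6 stereocentres are set. The precursor is an open-chain α-alkoxy aldehyde carrying the C4 PMB ether, a silyl-protected C1 carbinol, the C8 tiglate and the 3,4-disubstituted 2-silyloxyfuran.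

Key step: step 15

Remarks on the chemistry:
- Atom numbers are those of the germacranolide frame of the target: ring A = C1–C10, ring B = O–C6–C7=C11–C12, ring C = the C4–C5 epoxide, C13 = the oxymethyl carbon on C11. The target is 4R,5S,6S,8S,10R; the ring-closure product is 4R,5R,6S, and C5 is inverted when the epoxide closes.
- C1 is taken through the ring closure as a triethylsilyl-protected carbinol and is oxidized in the last step. A C1 ketone would be silylated or enolized (loss of C10) when the silyloxyfuran is made, could be attacked by C6 in a six-membered mode, and would form hemiketals with a free hydroxyl at C4 or C8.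
- For the same reason the tiglate is placed on C8 before the ring closure. C13 stays a silyl ether until the end, because an ester at C13 of a 2-silyloxyfuran would ionize.
- Assumption: (R)-linalool and (S)-but-3-yn-2-ol are taken as commercially available in high enantiomeric purity.

**Route**

Step 1
Reactants: 1 (R)-linalool
Product: 2 (R)-linalyl 4-methoxybenzyl ether
Conditions: KH, PMBCl, Bu4NI (cat.), THF, 0 °C → rt
Reagents that add atoms: 4-methoxybenzyl chloride, COc1ccc(CCl)cc1
Why: Williamson etherification of the tertiary alkoxide at benzylic carbon puts the chelating, oxidatively removable ether on the C4 oxygen without touching the C4 stereocentre, which comes from the starting material.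

Step 2
Reactants: 2 (R)-linalyl 4-methoxybenzyl ether
Product: 4 (4R)-4-[(4-methoxybenzyl)oxy]-4-methylhex-5-enal, via secondary ozonide 3 (not isolated)
Conditions: O3, CH2Cl2, −78 °C, Sudan Red 7B end point; then PPh3, −78 °C → rt
Reagents that add atoms: ozone, [O-][O+]=O
Why: Chemoselective ozonolysis: the electron-rich trisubstituted alkene is cleaved much faster than the monosubstituted vinyl group deactivated by its allylic oxygen, and reductive work-up gives the C1 aldehyde.

Step 3
Reactants: 5 (S)-but-3-yn-2-ol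
Product: 6 (S)-but-3-yn-2-yl methanesulfonate
Conditions: MsCl, Et3N, CH2Cl2, −78 → 0 °C
Reagents that add atoms: methanesulfonyl chloride, CS(=O)(=O)Cl
Why: O-Sulfonylation of the propargylic alcohol does not touch the C–O stereocentre, so the mesylate keeps the S configuration.

Step 4
Reactants: 4 (4R)-4-[(4-methoxybenzyl)oxy]-4-methylhex-5-enal; 6 (S)-but-3-yn-2-yl methanesulfonate
Product: 8 (3R,6S,7R)-3-[(4-methoxybenzyl)oxy]-3,7-dimethylnon-1-en-8-yn-6-ol, via allenylzinc reagent 7 (not isolated)
Conditions: Pd(OAc)2 (5 mol%), PPh3 (5 mol%), Et2Zn, THF, −78 → −20 °C; aq. NH4Cl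
Reagents that add atoms: none
Why: Marshall propargylation: zerovalent palladium opens the mesylate in an anti SN2′ sense, transmetalation gives the axially chiral allenylzinc 7, and its cyclic SE2′ addition to the aldehyde transfers this chirality to C10 (R) and gives the anti C1 carbinol, whose configuration is erased when C1 is oxidized at the end.

Step 5
Reactants: 8 (3R,6S,7R)-3-[(4-methoxybenzyl)oxy]-3,7-dimethylnon-1-en-8-yn-6-ol
Product: 9 triethylsilyl ether of 8
Conditions: TESCl, imidazole, DMF, 0 °C → rt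
Reagents that add atoms: chlorotriethylsilane, CC[Si](Cl)(CC)CC
Why: Silylation of the secondary alcohol; the triethylsilyl ether masks C1 through the organometallic and Lewis-acid steps and can be removed at the end with buffered fluoride.

Step 6
Reactants: 9 triethylsilyl ether of 8
Product: 11 (3R,4S,7R)-7-[(4-methoxybenzyl)oxy]-3,7-dimethyl-4-[(triethylsilyl)oxy]non-8-enal, via alkenylborane 10 (not isolated)
Conditions: Cy2BH, THF, 0 °C → rt; then 30% H2O2, aq. NaHCO3, 0 °C
Reagents that add atoms: hydrogen peroxide, OO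
Why: Hydroboration–oxidation of a terminal alkyne: the hindered dialkylborane adds once and anti-Markovnikov to the alkyne far faster than to the neopentyl-type vinyl group, and buffered peroxide turns the alkenylborane into the C8 aldehyde through its enol.

Step 7
Reactants: 12 methyl 3-hydroxypropanoate
Product: 13 methyl 3-[(tert-butyldimethylsilyl)oxy]propanoate
Conditions: TBSCl, imidazole, DMF, rt
Reagents that add atoms: tert-butyldimethylsilyl chloride, CC(C)(C)[Si](C)(C)Cl
Why: Routine silylation of the primary alcohol gives the C13 oxygen a group that is a poor donor and a poor leaving group in the later Lewis-acid step.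

Step 8
Reactants: 13 methyl 3-[(tert-butyldimethylsilyl)oxy]propanoate; 14 (benzyloxy)acetyl chloride
Product: 16 methyl 4-(benzyloxy)-2-{[(tert-butyldimethylsilyl)oxy]methyl}-3-oxobutanoate, via lithium enolate 15 (not isolated)
Conditions: LiN(iPr)2 (2.1 equiv), 13 (2.0 equiv), THF, −78 °C; then 14 (1.0 equiv), −78 °C; AcOH quench
Reagents that add atoms: none
Why: Crossed Claisen condensation: the preformed lithium enolate (two equivalents, because the β-keto ester is deprotonated as it forms) is C-acylated by the acid chloride at −78 °C, where the β-silyloxy enolate does not eliminate, and this bimolecular order fixes which carbon is the nucleophile, which a Dieckmann closure of the isomeric acyloxyacetate would not (Chan-type acyl shift).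

Step 9
Reactants: 16 methyl 4-(benzyloxy)-2-{[(tert-butyldimethylsilyl)oxy]methyl}-3-oxobutanoate
Product: 18 3-{[(tert-butyldimethylsilyl)oxy]methyl}-4-hydroxyfuran-2(5H)-one, via hydroxy keto ester 17 (not isolated)
Conditions: H2 (1 atm), 10% Pd/C, EtOAc, rt
Reagents that add atoms: none
Why: Hydrogenolysis of the benzyl ether frees the γ-hydroxyl, which lactonizes onto the methyl ester (5-exo-trig) to give the tetronic acid; the silyl ether is inert.

Step 10
Reactants: 18 3-{[(tert-butyldimethylsilyl)oxy]methyl}-4-hydroxyfuran-2(5H)-one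
Product: 19 4-{[(tert-butyldimethylsilyl)oxy]methyl}-5-oxo-2,5-dihydrofuran-3-yl trifluoromethanesulfonate
Conditions: Tf2O, iPr2NEt, CH2Cl2, −78 °C
Reagents that add atoms: trifluoromethanesulfonic anhydride, O=S(=O)(OS(=O)(=O)C(F)(F)F)C(F)(F)F
Why: Enol triflation at the C4 oxygen of the tetronic acid (C7 of the target) gives the vinyl triflate needed for the chromium-mediated coupling.

Step 11
Reactants: 11 (3R,4S,7R)-7-[(4-methoxybenzyl)oxy]-3,7-dimethyl-4-[(triethylsilyl)oxy]non-8-enal; 19 4-{[(tert-butyldimethylsilyl)oxy]methyl}-5-oxo-2,5-dihydrofuran-3-yl trifluoromethanesulfonate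
Product: 20 3-{[(tert-butyldimethylsilyl)oxy]methyl}-4-{(1S,3R,4S,7R)-1-hydroxy-7-[(4-methoxybenzyl)oxy]-3,7-dimethyl-4-[(triethylsilyl)oxy]non-8-en-1-yl}furan-2(5H)-one
Conditions: CrCl2 (10 mol%), chiral oxazoline sulfonamide ligand N-[2-(4-isopropyl-4,5-dihydrooxazol-2-yl)-6-methylphenyl]methanesulfonamide (11 mol%), 1,8-bis(dimethylamino)naphthalene (11 mol%), NiCl2(2,9-dimethyl-1,10-phenanthroline) (2 mol%), Mn powder, Cp2ZrCl2, LiCl, MeCN, rt
Reagents that add atoms: none
Why: Nozaki–Hiyama–Kishi coupling: nickel inserts into the vinyl triflate, the alkenyl group passes to chromium and adds chemoselectively to the aldehyde, and the chiral sulfonamide ligand on chromium sets C8 under reagent control (the remote C10 and C1 centres give no useful bias), the ligand antipode being chosen in a pilot run so that the 8S carbinol predominates.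

Step 12
Reactants: 20 (8S)-hydroxy butenolide with C5 vinyl group
Product: 22 (2R,5S,6R,8S)-8-(4-{[(tert-butyldimethylsilyl)oxy]methyl}-5-oxo-2,5-dihydrofuran-3-yl)-8-hydroxy-2-[(4-methoxybenzyl)oxy]-2,6-dimethyl-5-[(triethylsilyl)oxy]octanal, via vicinal diol 21 (not isolated)
Conditions: OsO4 (2 mol%), NaIO4, 2,6-lutidine, 1,4-dioxane/H2O (3:1), rt
Reagents that add atoms: osmium tetroxide (catalytic oxygen carrier), O=[Os](=O)(=O)=O; sodium periodate (terminal oxidant), [Na+].[O-]I(=O)(=O)=O
Why: Lemieux–Johnson cleavage: OsO4 dihydroxylates the monosubstituted vinyl group in preference to the tetrasubstituted, electron-poor butenolide alkene and periodate cleaves diol 21 to the non-enolizable C5 aldehyde; it is run before esterification because a tiglate alkene would compete.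

Step 13
Reactants: 22 C5 aldehyde with free C8 hydroxyl
Product: 23 (1S,3R,4S,7R)-1-(4-{[(tert-butyldimethylsilyl)oxy]methyl}-5-oxo-2,5-dihydrofuran-3-yl)-7-[(4-methoxybenzyl)oxy]-3,7-dimethyl-8-oxo-4-[(triethylsilyl)oxy]octyl (2E)-2-methylbut-2-enoate
Conditions: tigloyl chloride, pyridine, DMAP (cat.), CH2Cl2, 0 °C → rt
Reagents that add atoms: (E)-2-methylbut-2-enoyl chloride, C/C=C(\C)C(Cl)=O
Why: Nucleophile-catalysed acylation of the C8 hydroxyl with retention installs the final ester now, so that C8 never has to be a free hydroxyl once C1 is a ketone.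

Step 14
Reactants: 23 butenolide tiglate aldehyde
Product: 24 (1S,3R,4S,7R)-1-(4-{[(tert-butyldimethylsilyl)oxy]methyl}-5-[(triisopropylsilyl)oxy]furan-3-yl)-7-[(4-methoxybenzyl)oxy]-3,7-dimethyl-8-oxo-4-[(triethylsilyl)oxy]octyl (2E)-2-methylbut-2-enoate
Conditions: TIPSOTf, Et3N, CH2Cl2, −40 → 0 °C; pentane, filtration through Celite, used at once
Reagents that add atoms: triisopropylsilyl trifluoromethanesulfonate, CC(C)[Si](OS(=O)(=O)C(F)(F)F)(C(C)C)C(C)C
Why: Soft enolization: silylation of the lactone carbonyl and deprotonation at C6 by Et3N aromatize ring B to the 2-silyloxyfuran; the aldehyde has no α-hydrogen, the bulky silyl triflate is a poor promoter of premature aldol addition at low temperature, and non-aqueous work-up removes the ammonium triflate before the Lewis-acid step.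

Step 15
Reactants: 24 silyloxyfuran alkoxy aldehyde (seco compound)
Product: 25 (1S,4R,5R,6S,8S,10R)-13-[(tert-butyldimethylsilyl)oxy]-5-hydroxy-4-[(4-methoxybenzyl)oxy]-8-[(2E)-2-methylbut-2-enoyloxy]-1-[(triethylsilyl)oxy]germacr-7(11)-en-12,6-olide
Conditions: MgBr2·OEt2 (4 equiv), CH2Cl2/Et2O, −40 → −10 °C, 24 added by syringe pump to a final 1 mM; aq. NaHCO3
Reagents that add atoms: none
Why: Proposed new method: MgBr2 binds the C5 aldehyde oxygen and the C4 PMB ether oxygen in a five-membered chelate, the tethered 2-silyloxyfuran attacks the activated carbonyl through C6, and loss of the TIPS group from the O-silyl oxocarbenium ion (to bromide) leaves the C7=C11 butenolide. The closest known reaction type is the intermolecular Lewis-acid vinylogous Mukaiyama aldol addition of 2-silyloxyfurans to α-alkoxy aldehydes, not yet used to close a ten-membered carbocycle. Ring A closes in a 10-exo-trig mode, run at about 1 mM with slow addition so that cyclization outruns oligomerization. C5 is set by the Cram chelate, in which C6 enters on the face of the C4 methyl group away from the C3 chain (4,5-syn, 5R), and C6 by the synclinal, threo-selective approach usual for silyloxyfurans (5,6-syn, 6S). The step needs γ-regioselectivity and a single electrophile: C7 and C11 are fully substituted so only C6 can bond, and C1 is masked as a silyl ether so that no ketone competes for C6 in a six-membered mode. The silyl ethers at C1 and C13 and the ester at C8 are weak donors and poor leaving groups towards magnesium at low temperature, so the C4/C5 chelate should stay in control.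

Step 16
Reactants: 25 macrocyclic C5 carbinol with C4 PMB ether
Product: 26 (1S,4R,5R,6S,8S,10R)-13-[(tert-butyldimethylsilyl)oxy]-4,5-dihydroxy-8-[(2E)-2-methylbut-2-enoyloxy]-1-[(triethylsilyl)oxy]germacr-7(11)-en-12,6-olide
Conditions: DDQ, CH2Cl2/pH 7 phosphate buffer (10:1), 0 °C → rt
Reagents that add atoms: none
Why: Oxidative cleavage of the PMB ether by DDQ (hydride abstraction, then hydrolysis of the oxocarbenium ion by the buffer water) frees the C4 hydroxyl; silyl ethers, esters and the butenolide are inert.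

Step 17
Reactants: 26 macrocyclic 4,5-syn diol
Product: 27 (1S,4R,5S,6S,8S,10R)-13-[(tert-butyldimethylsilyl)oxy]-4,5-epoxy-8-[(2E)-2-methylbut-2-enoyloxy]-1-[(triethylsilyl)oxy]germacr-7(11)-en-12,6-olide
Conditions: PPh3, DIAD, toluene, 0 → 60 °C
Reagents that add atoms: none
Why: Mitsunobu-type cyclodehydration: the 1,2-diol gives a dioxaphosphorane that opens to the C5 oxyphosphonium and C4 alkoxide, and 3-exo-tet displacement at the secondary C5 inverts it (5R to 5S) while C4 is retained, which gives the cis epoxide (ring C).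

Step 18
Reactants: 27 bis-silyl epoxide
Product: 28 (1S,4R,5S,6S,8S,10R)-4,5-epoxy-1,13-dihydroxy-8-[(2E)-2-methylbut-2-enoyloxy]germacr-7(11)-en-12,6-olide
Conditions: HF·pyridine, pyridine, THF, 0 °C → rt; chromatography on Et3N-deactivated silica
Reagents that add atoms: none
Why: Fluoride cleavage of both silyl ethers; buffering with pyridine at low temperature keeps the medium too weakly acidic for opening of the epoxide by the freed C1 hydroxyl and too weakly basic for deprotonation at C6.

Step 19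
Reactants: 28 epoxy diol
Product: 29 (1S,4R,5S,6S,8S,10R)-13-acetoxy-4,5-epoxy-1-hydroxy-8-[(2E)-2-methylbut-2-enoyloxy]germacr-7(11)-en-12,6-olide
Conditions: AcCl, 2,4,6-collidine, CH2Cl2, −78 °C
Reagents that add atoms: acetyl chloride, CC(Cl)=O
Why: Kinetically selective acylation: at −78 °C with a hindered pyridine base the primary allylic C13 hydroxyl is acetylated much faster than the hindered secondary C1 hydroxyl.

Step 20
Reactants: 29 C1 carbinol
Product: 30 CNP0229937.1, (4R,5S,6S,8S,10R)-13-acetoxy-4,5-epoxy-1-oxo-8-[(2E)-2-methylbut-2-enoyloxy]germacr-7(11)-en-12,6-olide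
Conditions: Dess–Martin periodinane, NaHCO3, CH2Cl2, 0 °C → rt
Reagents that add atoms: none
Why: Dess–Martin oxidation of the C1 carbinol under bicarbonate buffering gives the ketone without epimerizing C10 or opening the epoxide; it comes last so that the ketone never meets a free hydroxyl at C4 or C8.

**Compound list**

1 | (R)-linalool, (3R)-3,7-dimethylocta-1,6-dien-3-ol | C=C[C@](C)(O)CCC=C(C)C | starting material
2 | 1-({[(3R)-3,7-dimethylocta-1,6-dien-3-yl]oxy}methyl)-4-methoxybenzene | C=C[C@](C)(OCc1ccc(OC)cc1)CCC=C(C)C | intermediate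
3 | 3,3-dimethyl-5-{(3R)-3-[(4-methoxybenzyl)oxy]-3-methylpent-4-en-1-yl}-1,2,4-trioxolane (secondary ozonide, ring carbon unassigned) | C=C[C@](C)(OCc1ccc(OC)cc1)CCC1OOC(C)(C)O1 | intermediate
4 | (4R)-4-[(4-methoxybenzyl)oxy]-4-methylhex-5-enal | C=C[C@](C)(OCc1ccc(OC)cc1)CCC=O | intermediate
5 | (S)-but-3-yn-2-ol | C[C@H](O)C#C | starting material
6 | (S)-but-3-yn-2-yl methanesulfonate | C[C@H](OS(C)(=O)=O)C#C | intermediate
7 | (aR)-buta-1,2-dien-1-yl(ethyl)zinc | CC[Zn]C([H])=[C@]=C([H])C | intermediate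
8 | (3R,6S,7R)-3-[(4-methoxybenzyl)oxy]-3,7-dimethylnon-1-en-8-yn-6-ol | C=C[C@](C)(OCc1ccc(OC)cc1)CC[C@H](O)[C@H](C)C#C | intermediate
9 | triethyl{[(3R,6S,7R)-3-[(4-methoxybenzyl)oxy]-3,7-dimethylnon-1-en-8-yn-6-yl]oxy}silane | C=C[C@](C)(OCc1ccc(OC)cc1)CC[C@H](O[Si](CC)(CC)CC)[C@H](C)C#C | intermediate
10 | dicyclohexyl{(1E,3R,4S,7R)-7-[(4-methoxybenzyl)oxy]-3,7-dimethyl-4-[(triethylsilyl)oxy]nona-1,8-dien-1-yl}borane | C=C[C@](C)(OCc1ccc(OC)cc1)CC[C@H](O[Si](CC)(CC)CC)[C@H](C)/C=C/B(C1CCCCC1)C1CCCCC1 | intermediate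
11 | (3R,4S,7R)-7-[(4-methoxybenzyl)oxy]-3,7-dimethyl-4-[(triethylsilyl)oxy]non-8-enal | C=C[C@](C)(OCc1ccc(OC)cc1)CC[C@H](O[Si](CC)(CC)CC)[C@H](C)CC=O | intermediate
12 | methyl 3-hydroxypropanoate | OCCC(=O)OC | starting material
13 | methyl 3-[(tert-butyldimethylsilyl)oxy]propanoate | COC(=O)CCO[Si](C)(C)C(C)(C)C | intermediate
14 | (benzyloxy)acetyl chloride | O=C(Cl)COCc1ccccc1 | starting material
15 | lithium enolate of 13 | [Li+].[O-]/C(OC)=C/CO[Si](C)(C)C(C)(C)C | intermediate
16 | methyl 4-(benzyloxy)-2-{[(tert-butyldimethylsilyl)oxy]methyl}-3-oxobutanoate (racemic, enolizable C2) | COC(=O)C(CO[Si](C)(C)C(C)(C)C)C(=O)COCc1ccccc1 | intermediate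
17 | methyl 2-{[(tert-butyldimethylsilyl)oxy]methyl}-4-hydroxy-3-oxobutanoate | COC(=O)C(CO[Si](C)(C)C(C)(C)C)C(=O)CO | intermediate
18 | 3-{[(tert-butyldimethylsilyl)oxy]methyl}-4-hydroxyfuran-2(5H)-one | O=C1OCC(O)=C1CO[Si](C)(C)C(C)(C)C | intermediate
19 | 4-{[(tert-butyldimethylsilyl)oxy]methyl}-5-oxo-2,5-dihydrofuran-3-yl trifluoromethanesulfonate | O=C1OCC(OS(=O)(=O)C(F)(F)F)=C1CO[Si](C)(C)C(C)(C)C | intermediate
20 | 3-{[(tert-butyldimethylsilyl)oxy]methyl}-4-{(1S,3R,4S,7R)-1-hydroxy-7-[(4-methoxybenzyl)oxy]-3,7-dimethyl-4-[(triethylsilyl)oxy]non-8-en-1-yl}furan-2(5H)-one | C=C[C@](C)(OCc1ccc(OC)cc1)CC[C@H](O[Si](CC)(CC)CC)[C@H](C)C[C@H](O)C1=C(CO[Si](C)(C)C(C)(C)C)C(=O)OC1 | intermediate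
21 | vicinal diol from the vinyl group of 20 (both epimers at the new carbinol) | OCC(O)[C@](C)(OCc1ccc(OC)cc1)CC[C@H](O[Si](CC)(CC)CC)[C@H](C)C[C@H](O)C1=C(CO[Si](C)(C)C(C)(C)C)C(=O)OC1 | intermediate
22 | (2R,5S,6R,8S)-8-(4-{[(tert-butyldimethylsilyl)oxy]methyl}-5-oxo-2,5-dihydrofuran-3-yl)-8-hydroxy-2-[(4-methoxybenzyl)oxy]-2,6-dimethyl-5-[(triethylsilyl)oxy]octanal | O=C[C@](C)(OCc1ccc(OC)cc1)CC[C@H](O[Si](CC)(CC)CC)[C@H](C)C[C@H](O)C1=C(CO[Si](C)(C)C(C)(C)C)C(=O)OC1 | intermediate
23 | (1S,3R,4S,7R)-1-(4-{[(tert-butyldimethylsilyl)oxy]methyl}-5-oxo-2,5-dihydrofuran-3-yl)-7-[(4-methoxybenzyl)oxy]-3,7-dimethyl-8-oxo-4-[(triethylsilyl)oxy]octyl (2E)-2-methylbut-2-enoate | O=C[C@](C)(OCc1ccc(OC)cc1)CC[C@H](O[Si](CC)(CC)CC)[C@H](C)C[C@H](OC(=O)/C(C)=C/C)C1=C(CO[Si](C)(C)C(C)(C)C)C(=O)OC1 | intermediate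
24 | (1S,3R,4S,7R)-1-(4-{[(tert-butyldimethylsilyl)oxy]methyl}-5-[(triisopropylsilyl)oxy]furan-3-yl)-7-[(4-methoxybenzyl)oxy]-3,7-dimethyl-8-oxo-4-[(triethylsilyl)oxy]octyl (2E)-2-methylbut-2-enoate (precursor of the key step) | O=C[C@](C)(OCc1ccc(OC)cc1)CC[C@H](O[Si](CC)(CC)CC)[C@H](C)C[C@H](OC(=O)/C(C)=C/C)c1coc(O[Si](C(C)C)(C(C)C)C(C)C)c1CO[Si](C)(C)C(C)(C)C | intermediate
25 | (1S,4R,5R,6S,8S,10R)-13-[(tert-butyldimethylsilyl)oxy]-5-hydroxy-4-[(4-methoxybenzyl)oxy]-8-[(2E)-2-methylbut-2-enoyloxy]-1-[(triethylsilyl)oxy]germacr-7(11)-en-12,6-olide (product of the key step) | C/C=C(\C)C(=O)O[C@H]1C[C@@H](C)[C@@H](O[Si](CC)(CC)CC)CC[C@@](C)(OCc3ccc(OC)cc3)[C@H](O)[C@H]2OC(=O)C(CO[Si](C)(C)C(C)(C)C)=C12 | intermediate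
26 | (1S,4R,5R,6S,8S,10R)-13-[(tert-butyldimethylsilyl)oxy]-4,5-dihydroxy-8-[(2E)-2-methylbut-2-enoyloxy]-1-[(triethylsilyl)oxy]germacr-7(11)-en-12,6-olide | C/C=C(\C)C(=O)O[C@H]1C[C@@H](C)[C@@H](O[Si](CC)(CC)CC)CC[C@@](C)(O)[C@H](O)[C@H]2OC(=O)C(CO[Si](C)(C)C(C)(C)C)=C12 | intermediate
27 | (1S,4R,5S,6S,8S,10R)-13-[(tert-butyldimethylsilyl)oxy]-4,5-epoxy-8-[(2E)-2-methylbut-2-enoyloxy]-1-[(triethylsilyl)oxy]germacr-7(11)-en-12,6-olide | C/C=C(\C)C(=O)O[C@H]1C[C@@H](C)[C@@H](O[Si](CC)(CC)CC)CC[C@@]2(C)O[C@H]2[C@H]2OC(=O)C(CO[Si](C)(C)C(C)(C)C)=C12 | intermediate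
28 | (1S,4R,5S,6S,8S,10R)-4,5-epoxy-1,13-dihydroxy-8-[(2E)-2-methylbut-2-enoyloxy]germacr-7(11)-en-12,6-olide | C/C=C(\C)C(=O)O[C@H]1C[C@@H](C)[C@@H](O)CC[C@@]2(C)O[C@H]2[C@H]2OC(=O)C(CO)=C12 | intermediate
29 | (1S,4R,5S,6S,8S,10R)-13-acetoxy-4,5-epoxy-1-hydroxy-8-[(2E)-2-methylbut-2-enoyloxy]germacr-7(11)-en-12,6-olide | C/C=C(\C)C(=O)O[C@H]1C[C@@H](C)[C@@H](O)CC[C@@]2(C)O[C@H]2[C@H]2OC(=O)C(COC(C)=O)=C12 | intermediate
30 | CNP0229937.1, (4R,5S,6S,8S,10R)-13-acetoxy-4,5-epoxy-1-oxo-8-[(2E)-2-methylbut-2-enoyloxy]germacr-7(11)-en-12,6-olide | C/C=C(\C)C(=O)O[C@H]1C[C@@H](C)C(=O)CC[C@@]2(C)O[C@H]2[C@H]2OC(=O)C(COC(C)=O)=C12 | target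

**Step count**

Total: 20 steps. Longest linear sequence: 15 steps (steps 1, 2, 4–6 and 11–20, from (R)-linalool).

**Steps most likely to fail**

Step 15 (ring closure). Intermolecular aldol oligomerization or loss of the silyl group from the furan may outrun the entropically and transannularly disfavoured ten-membered closure. The tether may also override the chelate and threo preferences, giving the wrong facial sense at C5 or C6.

The fallback uses known chemistry only: it makes the C5–C6 bond between two molecules and closes ring A at C7–C8. It sets out from 9 and 19 and comes back to the route at 25.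
- Lemieux–Johnson cleavage of the vinyl group of 9 (OsO4 cat., NaIO4, 2,6-lutidine) would give the alkynyl aldehyde F1.
- TIPSOTf/Et3N would convert 19 into the silyloxyfuran triflate F2.
- An intermolecular MgBr2·OEt2-mediated vinylogous Mukaiyama aldol addition of F2 to F1 (chelation control at C4/C5, threo preference at C5/C6) would give the open-chain C5 carbinol F3.
- Cy2BH followed by buffered H2O2 would turn its alkyne into the C8 aldehyde F4.
- An intramolecular Nozaki–Hiyama–Kishi reaction (CrCl2, NiCl2 cat., DMSO/THF, high dilution) would close ring A to the macrocyclic diol F5 (8S) and its C8 epimer F6 (8R), to be separated.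
- F5 would be acylated at the less hindered C8 hydroxyl with tigloyl chloride/pyridine. F6 would be esterified with tiglic acid, PPh3 and DIAD with inversion at C8. Both give 25.

Step 11 (fragment union). Facial selectivity at C8 may be poor, because ligand control has not been calibrated for a tetronate-derived alkenyl triflate and the substrate offers no bias of its own.

The fallback replaces reagent control by separation and a stereoinvertive esterification. It sets out from 11 and 19 and comes back at 23.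
- A ligand-free coupling (CrCl2, NiCl2 cat., DMF) would give 20 together with its C8 epimer F7, to be separated by chromatography. 20 continues as in the route.
- F7 would be cleaved (OsO4 cat., NaIO4, 2,6-lutidine) to the epimeric hydroxy aldehyde F8.
- F8 would be esterified with tiglic acid under Mitsunobu conditions (PPh3, DIAD, toluene, 0 °C) with inversion at C8, which gives 23.

Step 17 (epoxide closure). Once the C5 oxygen is activated, β-elimination towards the acidic C6–H (γ-position of the butenolide) may compete with 3-exo-tet closure, or the hindered C5 hydroxyl may not be activated at all.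

The fallback separates activation and closure. It sets out from 26 and comes back at 27.
- MsCl/Et3N in CH2Cl2 at −40 °C would sulfonylate only the secondary C5 hydroxyl and give the hydroxy mesylate F9.
- One equivalent of KN(SiMe3)2 in THF at −78 °C would deprotonate the C4 hydroxyl faster than C6–H, and the alkoxide would displace the mesylate with inversion to give 27.

Further compounds
F1 | step 15 | (2R,5S,6R)-2-[(4-methoxybenzyl)oxy]-2,6-dimethyl-5-[(triethylsilyl)oxy]oct-7-ynal | O=C[C@](C)(OCc1ccc(OC)cc1)CC[C@H](O[Si](CC)(CC)CC)[C@H](C)C#C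
F2 | step 15 | 4-{[(tert-butyldimethylsilyl)oxy]methyl}-5-[(triisopropylsilyl)oxy]furan-3-yl trifluoromethanesulfonate | CC(C)[Si](Oc1occ(OS(=O)(=O)C(F)(F)F)c1CO[Si](C)(C)C(C)(C)C)(C(C)C)C(C)C
F3 | step 15 | open-chain C5 carbinol butenolide triflate with terminal alkyne (C5–C6 bond formed, 4,5-syn and 5,6-syn) | C#C[C@@H](C)[C@@H](O[Si](CC)(CC)CC)CC[C@@](C)(OCc1ccc(OC)cc1)[C@H](O)[C@H]1OC(=O)C(CO[Si](C)(C)C(C)(C)C)=C1OS(=O)(=O)C(F)(F)F
F4 | step 15 | C8 aldehyde derived from F3 | O=CC[C@@H](C)[C@@H](O[Si](CC)(CC)CC)CC[C@@](C)(OCc1ccc(OC)cc1)[C@H](O)[C@H]1OC(=O)C(CO[Si](C)(C)C(C)(C)C)=C1OS(=O)(=O)C(F)(F)F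
F5 | step 15 | macrocyclic 5,8-diol (8S), 25 without its tigloyl group | O[C@H]1C[C@@H](C)[C@@H](O[Si](CC)(CC)CC)CC[C@@](C)(OCc3ccc(OC)cc3)[C@H](O)[C@H]2OC(=O)C(CO[Si](C)(C)C(C)(C)C)=C12
F6 | step 15 | C8 epimer (8R) of F5 | O[C@@H]1C[C@@H](C)[C@@H](O[Si](CC)(CC)CC)CC[C@@](C)(OCc3ccc(OC)cc3)[C@H](O)[C@H]2OC(=O)C(CO[Si](C)(C)C(C)(C)C)=C12
F7 | step 11 | C8 epimer (8R) of 20 | C=C[C@](C)(OCc1ccc(OC)cc1)CC[C@H](O[Si](CC)(CC)CC)[C@H](C)C[C@@H](O)C1=C(CO[Si](C)(C)C(C)(C)C)C(=O)OC1
F8 | step 11 | C8 epimer (8R) of 22 | O=C[C@](C)(OCc1ccc(OC)cc1)CC[C@H](O[Si](CC)(CC)CC)[C@H](C)C[C@@H](O)C1=C(CO[Si](C)(C)C(C)(C)C)C(=O)OC1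
F9 | step 17 | C5 methanesulfonate of diol 26 | C/C=C(\C)C(=O)O[C@H]1C[C@@H](C)[C@@H](O[Si](CC)(CC)CC)CC[C@@](C)(O)[C@H](OS(C)(=O)=O)[C@H]2OC(=O)C(CO[Si](C)(C)C(C)(C)C)=C12
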